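**Plan**

- Retrosynthesis: the aryl O–Si bond is cut first, then the alkene C–CH2OH bond (back to a (Z)-enol triflate), the enol C–OTf bond (back to an α-alkoxy ketone) and the C7 O–CH3 bond. The benzylic C1'–O ether bond is cut last; this separates a chromene carbinol (fragment 1) from a hydroxy ketone (fragment 2).
- Forward: the pyran ring of the chromene is the only ring built (condensation and oxa-6π closure on 4-bromoresorcinol), and C1'–C2' is added by lithiation and acetaldehyde. Fragment 2 comes from 2'-hydroxy-4'-methylacetophenone by silylation and Rubottom oxidation. The fragments are joined at C1'–O, and the chain is finished by methylation, triflation, Stille coupling and desilylation.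
- Enabling feature: the oxygen on C7 is ortho to C6, the ring carbon that carries C1', and the ring oxygen O1 on C8a is para to C6. With C7 as a free phenol the benzene ring can expel the C1' hydroxyl to give an ortho-quinone methide, whose C7 carbonyl oxygen is a binding site for a chiral Brønsted acid.
- Stereochemistry: (S) at C1' is set in the acid-controlled 1,4-addition, which is stereoconvergent from the racemic carbinol. The (Z) enol ether comes from a chelated (Z)-lithium enolate whose geometry is carried through triflation and cross-coupling.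

Key step: step 6

Assumption: the phosphoric acid is taken as whichever enantiomer has the pocket that leads to the (S)-ether.

**Route**

Step 1
Reactants: 1 4-bromoresorcinol; 2 3-methylbut-2-enal
Product: 4 6-bromo-2,2-dimethyl-2H-chromen-7-ol, via dienone 3 (not isolated)
Conditions: ethylenediammonium diacetate (20 mol %), toluene, reflux, 2 (1.1 equiv)
Reagents that add atoms: none
Why: Amine-catalysed Knoevenagel-type condensation at C6 of the resorcinol (the only free carbon para to a hydroxyl, since bromine blocks C4) should give dienone 3, which closes by oxa-6π electrocyclisation to the 2H-chromene.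

Step 2
Reactants: 4 6-bromo-2,2-dimethyl-2H-chromen-7-ol
Product: 6 racemic 1-(7-hydroxy-2,2-dimethyl-2H-chromen-6-yl)ethan-1-ol, via dilithio species 5 (not isolated)
Conditions: n-BuLi (2.2 equiv), THF, −78 → −20 °C; then MeCHO, −78 °C; aq NH4Cl
Reagents that add atoms: acetaldehyde, CC=O
Why: Deprotonation of the phenol followed by bromine–lithium exchange gives the ortho-lithio phenoxide 5, whose 1,2-addition to acetaldehyde should deliver the ortho-hydroxybenzylic alcohol as a racemate, which is acceptable because step 6 is stereoconvergent.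

Step 3
Reactants: 7 1-(2-hydroxy-4-methylphenyl)ethanone
Product: 8 1-[2-(tert-butyldimethylsilyloxy)-4-methylphenyl]ethan-1-one
Conditions: TBSCl, imidazole, DMF, rt → 40 °C
Reagents that add atoms: tert-butyldimethylsilyl chloride, CC(C)(C)[Si](C)(C)Cl
Why: Standard silylation of a phenol masks the cresol oxygen against the later amide base, Mitsunobu and zerovalent palladium steps and leaves a group that fluoride removes at the end.

Step 4
Reactants: 8 1-[2-(tert-butyldimethylsilyloxy)-4-methylphenyl]ethan-1-one
Product: 9 tert-butyldimethyl{5-methyl-2-[1-(trimethylsilyloxy)ethenyl]phenoxy}silane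
Conditions: TMSOTf, Et3N, CH2Cl2, 0 °C; cold NaHCO3 wash, used crude
Reagents that add atoms: trimethylsilyl trifluoromethanesulfonate, C[Si](C)(C)OS(=O)(=O)C(F)(F)F
Why: Soft enolisation of the aryl methyl ketone (silyl enol ether formation) needs no strong base, so the ortho silyl ether cannot migrate, and only one enol ether is possible.

Step 5
Reactants: 9 tert-butyldimethyl{5-methyl-2-[1-(trimethylsilyloxy)ethenyl]phenoxy}silane
Product: 12 1-[2-(tert-butyldimethylsilyloxy)-4-methylphenyl]-2-hydroxyethan-1-one, via silyloxy epoxide 10 (not isolated), via trimethylsilyloxy ketone 11 (not isolated)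
Conditions: mCPBA, CH2Cl2, −15 → 0 °C; then 1 M HCl, THF, 0 °C
Reagents that add atoms: 3-chloroperbenzoic acid, OOC(=O)c1cccc(Cl)c1
Why: Rubottom oxidation, in which epoxidation of the enol ether, opening of 10 with 1,4-silyl shift to 11 and mild acid hydrolysis of the trimethylsilyl ether should give the primary α-hydroxy ketone while the acid-stable aryl silyl ether stays on.

Step 6
Reactants: 6 racemic 1-(7-hydroxy-2,2-dimethyl-2H-chromen-6-yl)ethan-1-ol; 12 1-[2-(tert-butyldimethylsilyloxy)-4-methylphenyl]-2-hydroxyethan-1-one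
Product: 14 1-[2-(tert-butyldimethylsilyloxy)-4-methylphenyl]-2-[(1S)-1-(7-hydroxy-2,2-dimethyl-2H-chromen-6-yl)ethoxy]ethan-1-one, via ortho-quinone methide 13 (not isolated)
Conditions: TRIP [3,3'-bis(2,4,6-triisopropylphenyl)-1,1'-binaphthyl-2,2'-diyl hydrogen phosphate] (10 mol %; the enantiomer that gives the (S)-ether), 12 (2 equiv), 4 Å MS, toluene, 0 °C, slow addition of 6
Reagents that add atoms: none
Why: The phosphoric acid protonates the benzylic hydroxyl of 6 and, pushed by the C7 phenol and the para oxygen O1, water leaves to give the (E)-ortho-quinone methide 13, which stays hydrogen-bonded through its C7 carbonyl oxygen to the acid while the phosphoryl oxygen holds the primary hydroxyl of 12; 1,4-addition of that oxygen to C1' restores the aromatic ring. The closest known reaction type is the chiral phosphoric acid catalysed enantioselective addition of alcohols to ortho-quinone methides generated in situ from ortho-hydroxybenzylic alcohols, of which a methyl-substituted methide is a demanding member. No ring is closed; one C–O bond and one stereocentre are formed. C1' is set by the chiral pocket of the bifunctional acid, which leaves one face of the planar methide open, and since both enantiomers of 6 and the vinyl phenol tautomer of 13 all pass through 13 the step is stereoconvergent. The step needs enantiofacial selectivity and capture by the primary alcohol in preference to water, the phenol or a second methide; the two-point binding through the ortho carbonyl oxygen, the excess of 12, the sieves, the low standing concentration of 13 and the low temperature should secure this. The low temperature also keeps the step under kinetic control, since the doubly donor-activated ether could otherwise re-ionise.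

Step 7
Reactants: 14 1-[2-(tert-butyldimethylsilyloxy)-4-methylphenyl]-2-[(1S)-1-(7-hydroxy-2,2-dimethyl-2H-chromen-6-yl)ethoxy]ethan-1-one
Product: 15 1-[2-(tert-butyldimethylsilyloxy)-4-methylphenyl]-2-[(1S)-1-(7-methoxy-2,2-dimethyl-2H-chromen-6-yl)ethoxy]ethan-1-one
Conditions: MeOH (3 equiv), PPh3, DIAD, THF, 0 °C → rt
Reagents that add atoms: methanol, CO
Why: Mitsunobu etherification of the phenol with methanol runs under neutral conditions, so neither phenoxide-triggered re-ionisation at C1' nor methanolysis of the aryl silyl ether should occur, and the stereocentre is not involved.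

Step 8
Reactants: 15 1-[2-(tert-butyldimethylsilyloxy)-4-methylphenyl]-2-[(1S)-1-(7-methoxy-2,2-dimethyl-2H-chromen-6-yl)ethoxy]ethan-1-one
Product: 17 (Z)-1-[2-(tert-butyldimethylsilyloxy)-4-methylphenyl]-2-[(1S)-1-(7-methoxy-2,2-dimethyl-2H-chromen-6-yl)ethoxy]ethenyl trifluoromethanesulfonate, via lithium enolate 16 (not isolated)
Conditions: LiN(SiMe3)2, THF, −78 °C; then Comins' reagent, −78 → −40 °C; aq NH4Cl
Reagents that add atoms: N-(5-chloropyridin-2-yl)-1,1,1-trifluoro-N-(trifluoromethylsulfonyl)methanesulfonamide (Comins' reagent), FC(F)(F)S(=O)(=O)N(c1ccc(Cl)cn1)S(=O)(=O)C(F)(F)F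
Why: Kinetic deprotonation of the α-alkoxy aryl ketone should give the (Z)-enolate 16, held by lithium chelation between the enolate and ether oxygens and free of aryl/alkoxy strain, and enolate O-triflation at low temperature fixes that geometry before silyl migration or Wittig rearrangement can compete.

Step 9
Reactants: 17 (Z)-1-[2-(tert-butyldimethylsilyloxy)-4-methylphenyl]-2-[(1S)-1-(7-methoxy-2,2-dimethyl-2H-chromen-6-yl)ethoxy]ethenyl trifluoromethanesulfonate
Product: 18 (2Z)-2-[2-(tert-butyldimethylsilyloxy)-4-methylphenyl]-3-[(1S)-1-(7-methoxy-2,2-dimethyl-2H-chromen-6-yl)ethoxy]prop-2-en-1-ol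
Conditions: Bu3SnCH2OH (1.5 equiv), Pd(PPh3)4 (10 mol %), LiCl (3 equiv), 1,4-dioxane, 90 °C
Reagents that add atoms: (tributylstannyl)methanol, CCCC[Sn](CCCC)(CCCC)CO
Why: Stille coupling of the enol triflate with the hydroxymethyl stannane should replace the triflate by CH2OH with retention of alkene geometry, LiCl assisting transmetalation, so the ether oxygen and CH2OH end up cis as the target requires.

Step 10
Reactants: 18 (2Z)-2-[2-(tert-butyldimethylsilyloxy)-4-methylphenyl]-3-[(1S)-1-(7-methoxy-2,2-dimethyl-2H-chromen-6-yl)ethoxy]prop-2-en-1-ol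
Product: 19 (2Z)-2-(2-hydroxy-4-methylphenyl)-3-[(1S)-1-(7-methoxy-2,2-dimethyl-2H-chromen-6-yl)ethoxy]prop-2-en-1-ol (CNP0279099.1)
Conditions: Bu4NF (1.1 equiv), THF, 0 °C; aq NH4Cl
Reagents that add atoms: none
Why: Fluoride desilylation of the aryl silyl ether is non-acidic, so the acid-labile enol ether, the benzylic ether at C1' and the allylic alcohol should be left untouched.

**Compound list**

1 | 4-bromoresorcinol (4-bromobenzene-1,3-diol) | Oc1ccc(Br)c(O)c1 | starting material
2 | 3-methylbut-2-enal | CC(C)=CC=O | starting material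
3 | (6Z)-4-bromo-3-hydroxy-6-(3-methylbut-2-en-1-ylidene)cyclohexa-2,4-dien-1-one | CC(C)=C/C=C1\C(=O)C=C(O)C(Br)=C1 | intermediate
4 | 6-bromo-2,2-dimethyl-2H-chromen-7-ol | CC1(C)C=Cc2cc(Br)c(O)cc2O1 | intermediate
5 | lithium 6-lithio-2,2-dimethyl-2H-chromen-7-olate | [Li]Oc1cc2OC(C)(C)C=Cc2cc1[Li] | intermediate
6 | racemic 1-(7-hydroxy-2,2-dimethyl-2H-chromen-6-yl)ethan-1-ol | CC(O)c1cc2C=CC(C)(C)Oc2cc1O | intermediate
7 | 1-(2-hydroxy-4-methylphenyl)ethanone | CC(=O)c1ccc(C)cc1O | starting material
8 | 1-[2-(tert-butyldimethylsilyloxy)-4-methylphenyl]ethan-1-one | CC(=O)c1ccc(C)cc1O[Si](C)(C)C(C)(C)C | intermediate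
9 | tert-butyldimethyl{5-methyl-2-[1-(trimethylsilyloxy)ethenyl]phenoxy}silane | C=C(O[Si](C)(C)C)c1ccc(C)cc1O[Si](C)(C)C(C)(C)C | intermediate
10 | racemic tert-butyldimethyl{5-methyl-2-[2-(trimethylsilyloxy)oxiran-2-yl]phenoxy}silane | C[Si](C)(C)OC1(CO1)c1ccc(C)cc1O[Si](C)(C)C(C)(C)C | intermediate
11 | 1-[2-(tert-butyldimethylsilyloxy)-4-methylphenyl]-2-(trimethylsilyloxy)ethan-1-one | C[Si](C)(C)OCC(=O)c1ccc(C)cc1O[Si](C)(C)C(C)(C)C | intermediate
12 | 1-[2-(tert-butyldimethylsilyloxy)-4-methylphenyl]-2-hydroxyethan-1-one | O=C(CO)c1ccc(C)cc1O[Si](C)(C)C(C)(C)C | intermediate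
13 | (6E)-6-ethylidene-2,2-dimethyl-2H-chromen-7(6H)-one | C/C=C1\C=C2C=CC(C)(C)OC2=CC1=O | intermediate
14 | 1-[2-(tert-butyldimethylsilyloxy)-4-methylphenyl]-2-[(1S)-1-(7-hydroxy-2,2-dimethyl-2H-chromen-6-yl)ethoxy]ethan-1-one | Oc1cc2c(cc1[C@H](C)OCC(=O)c3ccc(C)cc3O[Si](C)(C)C(C)(C)C)C=CC(C)(C)O2 | intermediate
15 | 1-[2-(tert-butyldimethylsilyloxy)-4-methylphenyl]-2-[(1S)-1-(7-methoxy-2,2-dimethyl-2H-chromen-6-yl)ethoxy]ethan-1-one | COc1cc2c(cc1[C@H](C)OCC(=O)c3ccc(C)cc3O[Si](C)(C)C(C)(C)C)C=CC(C)(C)O2 | intermediate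
16 | lithium (Z)-1-[2-(tert-butyldimethylsilyloxy)-4-methylphenyl]-2-[(1S)-1-(7-methoxy-2,2-dimethyl-2H-chromen-6-yl)ethoxy]ethen-1-olate | COc1cc2c(cc1[C@H](C)O/C=C(\O[Li])c3ccc(C)cc3O[Si](C)(C)C(C)(C)C)C=CC(C)(C)O2 | intermediate
17 | (Z)-1-[2-(tert-butyldimethylsilyloxy)-4-methylphenyl]-2-[(1S)-1-(7-methoxy-2,2-dimethyl-2H-chromen-6-yl)ethoxy]ethenyl trifluoromethanesulfonate | COc1cc2c(cc1[C@H](C)O/C=C(\OS(=O)(=O)C(F)(F)F)c3ccc(C)cc3O[Si](C)(C)C(C)(C)C)C=CC(C)(C)O2 | intermediate
18 | (2Z)-2-[2-(tert-butyldimethylsilyloxy)-4-methylphenyl]-3-[(1S)-1-(7-methoxy-2,2-dimethyl-2H-chromen-6-yl)ethoxy]prop-2-en-1-ol | COc1cc2c(cc1[C@H](C)O/C=C(\CO)c3ccc(C)cc3O[Si](C)(C)C(C)(C)C)C=CC(C)(C)O2 | intermediate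
19 | (2Z)-2-(2-hydroxy-4-methylphenyl)-3-[(1S)-1-(7-methoxy-2,2-dimethyl-2H-chromen-6-yl)ethoxy]prop-2-en-1-ol | COc1cc2c(cc1[C@H](C)O/C=C(\CO)c3ccc(C)cc3O)C=CC(C)(C)O2 | target

**Step count**

Total: 10 steps. Longest linear sequence: 8 steps (steps 3 to 10, from 7).

**Steps most likely to fail**

Step 6. The enantiomeric purity may erode because the ether, activated by both the ortho and the para oxygen, re-ionises under the acid. The methide may also drain into vinyl-phenol formation and self-condensation faster than the primary alcohol captures it.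

The fallback sets the stereocentre by reagent-controlled ketone reduction and forms the O–CH2 bond in place of the C1'–O bond. It sets out from 6 and 8 and returns at 15.
- Selective O-methylation of the phenol of 6 (MeI, K2CO3, acetone) should give racemic 1-(7-methoxy-2,2-dimethyl-2H-chromen-6-yl)ethan-1-ol F1.
- Oxidation with MnO2 should give 1-(7-methoxy-2,2-dimethyl-2H-chromen-6-yl)ethan-1-one F2.
- Corey–Bakshi–Shibata reduction ((R)-2-methyl-CBS-oxazaborolidine, BH3·SMe2, THF) should give (1S)-1-(7-methoxy-2,2-dimethyl-2H-chromen-6-yl)ethan-1-ol F3.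
- In parallel, 8 is taken through detrifluoroacetylative diazo transfer (LiN(SiMe3)2, CF3CO2CH2CF3; then MsN3, Et3N, H2O, MeCN). This passes through 1-[2-(tert-butyldimethylsilyloxy)-4-methylphenyl]-4,4,4-trifluorobutane-1,3-dione F4 to 2-diazo-1-[2-(tert-butyldimethylsilyloxy)-4-methylphenyl]ethan-1-one F5.
- Rh2(OAc)4-catalysed O–H insertion of the carbenoid from F5 into F3 (CH2Cl2, rt, slow addition of F5) should give 15 with C1' untouched.

Step 9. Transmetalation of the hydroxymethyl stannane onto the hindered, electron-rich alkenyl palladium intermediate may be sluggish, so that butyl transfer, protodestannylation or reduction of the triflate takes over.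

The fallback replaces tin by carbon monoxide. It sets out from 17 and returns at 18.
- Methoxycarbonylation (Pd(OAc)2, PPh3, CO 1 atm, MeOH, Et3N, DMF, 60 °C) should give methyl (2Z)-2-[2-(tert-butyldimethylsilyloxy)-4-methylphenyl]-3-[(1S)-1-(7-methoxy-2,2-dimethyl-2H-chromen-6-yl)ethoxy]prop-2-enoate F6 with retention of geometry.
- Reduction with iBu2AlH (CH2Cl2, −78 °C) should give 18.

Step 1. Carbon–carbon bond formation may occur at C2 of the resorcinol, between the two hydroxyls, in place of C6, or a second condensation may take place on the remaining phenol; either gives the wrong ring fusion.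

The fallback builds the pyran ring by acylation, where ortho-acylation at the unhindered C6 is reliable. It sets out from 1 and returns at 4.
- Friedel–Crafts acylation and oxa-Michael closure with 3-methylbut-2-enoic acid in Eaton's reagent (P2O5 in MeSO3H, 70 °C) should give 6-bromo-7-hydroxy-2,2-dimethylchroman-4-one F7.
- Reduction with LiAlH4 (THF, 0 °C → rt) should give racemic 6-bromo-2,2-dimethylchromane-4,7-diol F8.
- Acid-catalysed dehydration (TsOH, toluene, reflux) should give 4.

**Further compounds**

F1 | step 6 | racemic 1-(7-methoxy-2,2-dimethyl-2H-chromen-6-yl)ethan-1-ol | COc1cc2OC(C)(C)C=Cc2cc1C(C)O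
F2 | step 6 | 1-(7-methoxy-2,2-dimethyl-2H-chromen-6-yl)ethan-1-one | COc1cc2OC(C)(C)C=Cc2cc1C(C)=O
F3 | step 6 | (1S)-1-(7-methoxy-2,2-dimethyl-2H-chromen-6-yl)ethan-1-ol | COc1cc2c(cc1[C@H](C)O)C=CC(C)(C)O2
F4 | step 6 | 1-[2-(tert-butyldimethylsilyloxy)-4-methylphenyl]-4,4,4-trifluorobutane-1,3-dione | O=C(CC(=O)C(F)(F)F)c1ccc(C)cc1O[Si](C)(C)C(C)(C)C
F5 | step 6 | 2-diazo-1-[2-(tert-butyldimethylsilyloxy)-4-methylphenyl]ethan-1-one | [N-]=[N+]=CC(=O)c1ccc(C)cc1O[Si](C)(C)C(C)(C)C
F6 | step 9 | methyl (2Z)-2-[2-(tert-butyldimethylsilyloxy)-4-methylphenyl]-3-[(1S)-1-(7-methoxy-2,2-dimethyl-2H-chromen-6-yl)ethoxy]prop-2-enoate | COc1cc2c(cc1[C@H](C)O/C=C(\C(=O)OC)c3ccc(C)cc3O[Si](C)(C)C(C)(C)C)C=CC(C)(C)O2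
F7 | step 1 | 6-bromo-7-hydroxy-2,2-dimethylchroman-4-one | CC1(C)CC(=O)c2cc(Br)c(O)cc2O1
F8 | step 1 | racemic 6-bromo-2,2-dimethylchromane-4,7-diol | CC1(C)CC(O)c2cc(Br)c(O)cc2O1
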